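The leftover of the grey run opens the matter: target stands at 69.7 % after 5.00 d and gained 1.4 percentage points since the reading before, so 30.3 % of the substrate charged remains uncoupled.

all flasks: free catalyst 0.2 mol%

| charge | substrate | partner | second catalyst | remark | time |
|---|---|---|---|---|---|
| grey | 21 mM | 2 equiv | 5 mol% | run made earlier |  |
| green | 21 mM | 1.3 equiv | 5 mol% | run made earlier |  |
| blue | 21 mM | 3 equiv | 5 mol% | run made earlier |  |
| amber | 21 mM | 2 equiv | 10 mol% | run made earlier |  |
| beta | 21 mM | 2.00 equiv | 5 mol% | everything together at the start | 5.0 d |
| eta | 21 mM | 2.00 equiv (in portions, 2, over 4.0 d) | 5 mol% | first portion at the start, last at 4.0 d | 5.0 d |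
| zeta | 21 mM (fed, over 25 h) | 2.00 equiv | 5 mol% | all else is in the flask from the start; the feed brings no volume worth counting | 5.0 d |
| gamma | 21 mM (fed, over 4.0 d) | 2.00 equiv | 5 mol% | all else is in the flask from the start; the feed brings no volume worth counting | 5.0 d |
| theta | 21 mM | 2.00 equiv (fed, over 4.0 d) | 5 mol% | all else is in the flask from the start; the feed brings no volume worth counting | 5.0 d |

| grey: time / d | grey: target / % | green: time / d | green: target / % | blue: time / d | blue: target / % | amber: time / d | amber: target / % |
|---|---|---|---|---|---|---|---|
| 1.25 | 46.4 | 0.417 | 12.8 | 0.417 | 27.5 | 0.417 | 33.5 |
| 2.50 | 62.5 | 1.04 | 29.1 | 1.04 | 56.3 | 1.04 | 62.2 |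
| 4.00 | 68.3 | 2.08 | 42.6 | 2.08 | 74.1 | 2.08 | 78.2 |
| 5.00 | 69.7 | 3.00 | 47.2 | 3.00 | 80.6 | 3.00 | 82.7 |

(readings scatter by 0.5 percentage points)

1. which flask leads in amount of target, in percent of the substrate charged ("all alike" within 1.5 percentage points) (beta / eta / zeta / gamma / theta / all alike)
2. how much target is there at the end, in percent of the substrate charged: beta
3. how much target is there at the end, in percent of the substrate charged: eta
4. how much target is there at the end, in percent of the substrate charged: zeta
5. how much target is there at the end, in percent of the substrate charged: gamma
6. how much target is there at the end, in percent of the substrate charged: theta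

- reactions considered so far: substrate + free catalyst -> free catalyst + intermediate; partner + second catalyst + intermediate -> second catalyst + target; partner -> decomposed reagent

Substrate becomes intermediate under the free catalyst, a step this reckoning takes as immediate. Partner then has two fates: at fixed second catalyst it couples at kc[intermediate] per unit of partner, and it decomposes at kd. The two rates are equal at [intermediate] = K = kd/kc. Dividing one rate by the other and integrating gives a balance: partner used equals target formed plus K·ln([intermediate] at the start/[intermediate] now). Counting the grey charge as used by its last reading gives 22.9 mM, the break-even level between coupling and decomposition. The same balance puts [partner] in the blue run at 32.2 mM after 1.04 d. The logarithm of the intermediate left measures kc times the area under [partner], so a trapezoid over the blue readings gives an estimate of kd, 0.383 d⁻¹.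

A steady substrate feed delivers its average parcel at half the feed time, so this reckoning treats the flask as a batch holding a surviving charge, the partner charge times exp(−kd × feed time/2). For zeta that is 34.4 mM, and for gamma 19.5 mM. At the high end the balance, drawn as a straight line around half of the substrate coupled, gives an estimate of 62.0 % for zeta and 39.7 % for gamma. At the low end the logarithm shrinks to the fraction coupled, so target is the surviving charge divided by [substrate charged] + K.

The forecast reads: beta 70 %, eta 56 %, zeta 50 %, gamma 36 %, theta 61 %, with beta leading, and “the slower the feed, the worse it gets”. On zeta it stands 12 points lower than this reckoning.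

The flasks give beta 69.7 %, eta 58.2 %, zeta 60.0 %, gamma 37.7 % and theta 64.9 %, and beta leads.

    substrate + free catalyst → free catalyst + intermediate (k = 7300 M⁻¹ h⁻¹)
    partner + second catalyst + intermediate → second catalyst + target (k = 840 M⁻² h⁻¹)
    partner → decomposed reagent (k = 0.0170 h⁻¹)

Zeta lands 10 points above the forecast. Priced with K, the target at the end of gamma costs 18.7 mM of partner against the reckoned surviving charge of 19.5 mM. Taking the decomposition step away narrows the gap between beta and gamma from 32 points to 15 points, so that step carries 17 points of the gap, not the whole of it.

Gamma's neighbour with 0.500 equiv of partner is reckoned to have a surviving charge of 4.88 mM, and the low end gives 11.1 % of target. The flask gives 11.5 %.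

The runs come from a simulation for substances that don't exist.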